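**Retrosynthetic overview**
1. Target ⇐ heptabenzyl diketone 32 (neutral hydrogenolysis) ⇐ bis(chroman-4-ol) 31; both C4 carbonyls are carried as alcohols, so the epimerisable cis C3–H never meets base as a ketone.
2. Upper ring C: O1–C8a by intramolecular copper-catalysed O-arylation (retention at C2); C4–C4a by aryl Grignard addition to aldehyde 24.
3. Key C2–C3 bond: Evans boron syn-aldol of the (lower-unit-8-yl)acetyl imide 18 with 3,4-bis(benzyloxy)benzaldehyde; the syn aldol becomes the 2,3-cis pair.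
4. Lower unit first: phloroacetophenone → Claisen allyl → chromone → rhodium-catalysed asymmetric 1,4-arylation (2S) → reduce, silylate, cleave allyl to the acetic acid.
5. Ring order: lower ring A (bought) → lower ring C → upper ring C, closed onto a preformed upper ring A.

Assumption: the SMILES is read literally, i.e. (2R,3R) in the upper flavanone (2-aryl and 3-aryl cis) and (2S) in the lower one.

Abbreviations: Chr = (2S,4S)-5,7-bis(benzyloxy)-2-[4-(benzyloxy)phenyl]-4-(tert-butyldimethylsilyloxy)chroman-8-yl; Chr-OH = the same group with a free 4-OH; Bn = benzyl, TBS = tert-butyldimethylsilyl, TES = triethylsilyl.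

**Step 1**
Reactants: 1 2',4',6'-trihydroxyacetophenone
Product: 2 1-[2,4-bis(benzyloxy)-6-hydroxyphenyl]ethanone
Conditions: BnBr (2.05 equiv), K2CO3, DMF, rt
Reagents that add atoms: benzyl bromide, BrCc1ccccc1
Why: Williamson etherification; the hydroxyl hydrogen-bonded to the acetyl carbonyl is far less nucleophilic, so only the other two are benzylated.

**Step 2**
Reactants: 2 1-[2,4-bis(benzyloxy)-6-hydroxyphenyl]ethanone; 3 allyl bromide
Product: 4 1-[2-(allyloxy)-4,6-bis(benzyloxy)phenyl]ethanone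
Conditions: K2CO3, DMF, 70 °C
Reagents that add atoms: none
Why: Williamson allylation of the chelated phenol under forcing conditions.

**Step 3**
Reactants: 4 1-[2-(allyloxy)-4,6-bis(benzyloxy)phenyl]ethanone
Product: 6 1-[3-allyl-4,6-bis(benzyloxy)-2-hydroxyphenyl]ethanone, via dienone 5 (not isolated)
Conditions: PhNEt2, 200 °C
Reagents that add atoms: none
Why: aromatic Claisen rearrangement; the [3,3] shift can only reach the one free ortho carbon (the other bears the acetyl), and the dienone then tautomerises.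

**Step 4**
Reactants: 6 1-[3-allyl-4,6-bis(benzyloxy)-2-hydroxyphenyl]ethanone; 7 N,N-dimethylformamide dimethyl acetal
Product: 9 8-allyl-5,7-bis(benzyloxy)-4H-chromen-4-one, via enaminone 8 (not isolated)
Conditions: 7, toluene, 100 °C; then AcOH, 90 °C
Reagents that add atoms: none
Why: condensation of the methyl ketone to the enaminone, then acid-promoted addition–elimination of the phenol closes the chromone (lower ring C).

**Step 5**
Reactants: 9 8-allyl-5,7-bis(benzyloxy)-4H-chromen-4-one; 10 4-(benzyloxy)phenylboronic acid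
Product: 11 (2S)-8-allyl-5,7-bis(benzyloxy)-2-[4-(benzyloxy)phenyl]chroman-4-one
Conditions: [RhCl(C2H4)2]2 (1.5 mol %), MeO-F12-BIPHEP (3.3 mol %), KOH (10 mol %), toluene/H2O, 25 °C
Reagents that add atoms: none
Why: Hayashi–Miyaura rhodium-catalysed asymmetric 1,4-addition, in which the aryl–rhodium species on the electron-poor chiral bisphosphine adds to one face of the chromone C2 and sets 2S (the ligand antipode used is the one that a CD check of 11 shows to give 2S).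

**Step 6**
Reactants: 11 (2S)-8-allyl-5,7-bis(benzyloxy)-2-[4-(benzyloxy)phenyl]chroman-4-one
Product: 12 (2S,4S)-8-allyl-5,7-bis(benzyloxy)-2-[4-(benzyloxy)phenyl]chroman-4-ol
Conditions: NaBH4, THF/MeOH, 0 °C
Reagents that add atoms: none
Why: borohydride reduction masks the enolisable, base-sensitive flavanone ketone; hydride attack gives the 2,4-cis alcohol, a centre that is re-oxidised in step 20.

**Step 7**
Reactants: 12 (2S,4S)-8-allyl-5,7-bis(benzyloxy)-2-[4-(benzyloxy)phenyl]chroman-4-ol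
Product: 13 (2S,4S)-8-allyl-5,7-bis(benzyloxy)-2-[4-(benzyloxy)phenyl]-4-(tert-butyldimethylsilyloxy)chromane
Conditions: TBSCl, imidazole, DMAP (cat.), DMF, 40 °C
Reagents that add atoms: tert-butyldimethylsilyl chloride, CC(C)(C)[Si](C)(C)Cl
Why: silyl ether formation under base-only conditions protects the ionisable benzylic alcohol.

**Step 8**
Reactants: 13 (2S,4S)-8-allyl-5,7-bis(benzyloxy)-2-[4-(benzyloxy)phenyl]-4-(tert-butyldimethylsilyloxy)chromane
Product: 14 2-[Chr]acetaldehyde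
Conditions: OsO4 (2 mol %), NaIO4, 2,6-lutidine, dioxane/H2O, rt
Reagents that add atoms: osmium tetroxide, O=[Os](=O)(=O)=O; sodium periodate, [Na+].[O-]I(=O)(=O)=O (together they supply the aldehyde oxygen)
Why: Lemieux–Johnson oxidative cleavage of the only alkene.

**Step 9**
Reactants: 14 2-[Chr]acetaldehyde
Product: 15 2-[Chr]acetic acid
Conditions: NaClO2, NaH2PO4, 2-methyl-2-butene (30 equiv), t-BuOH/THF/H2O, 0 °C
Reagents that add atoms: sodium chlorite, [Na+].[O-]Cl=O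
Why: Pinnick oxidation; the large excess of alkene scavenges hypochlorite before it can chlorinate the electron-rich ring.

**Step 10**
Reactants: 15 2-[Chr]acetic acid; 16 (R)-4-benzyloxazolidin-2-one
Product: 18 (4R)-4-benzyl-3-{2-[Chr]acetyl}oxazolidin-2-one, via mixed pivalic anhydride 17 (not isolated)
Conditions: PivCl, Et3N, THF, −20 °C; then 16, LiCl, −20 °C to rt
Reagents that add atoms: none
Why: N-acylation of the oxazolidinone through the mixed anhydride with LiCl/Et3N activation, which avoids any strong base.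

**Step 11 (key step)**
Reactants: 18 (4R)-4-benzyl-3-{2-[Chr]acetyl}oxazolidin-2-one; 19 3,4-bis(benzyloxy)benzaldehyde
Product: 21 (4R)-4-benzyl-3-{(2R,3R)-3-[3,4-bis(benzyloxy)phenyl]-3-hydroxy-2-[Chr]propanoyl}oxazolidin-2-one, via Z-dibutylboron enolate 20 (not isolated)
Conditions: i-Pr2NEt then Bu2BOTf, CH2Cl2, −78 to 0 °C; 19, −78 to 0 °C; pH 7 buffer, MeOH, H2O2, 0 °C
Reagents that add atoms: none
Why: Evans boron syn-aldol; the Z-enolate reacts through a Zimmerman–Traxler chair on the face dictated by the (R)-benzyl auxiliary, giving the (2R,3R) syn adduct whose two new centres become C3 and C2 of the upper ring.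

**Step 12**
Reactants: 21 the syn-aldol adduct
Product: 22 (4R)-4-benzyl-3-{(2R,3R)-3-[3,4-bis(benzyloxy)phenyl]-2-[Chr]-3-(triethylsilyloxy)propanoyl}oxazolidin-2-one
Conditions: TESCl, imidazole, DMF, 0 °C to rt
Reagents that add atoms: triethylsilyl chloride, CC[Si](Cl)(CC)CC
Why: silylation blocks retro-aldol cleavage in the following steps.

**Step 13**
Reactants: 22 the TES-protected aldol imide
Product: 23 (2S,3R)-3-[3,4-bis(benzyloxy)phenyl]-2-[Chr]-3-(triethylsilyloxy)propan-1-ol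
Conditions: LiBH4, MeOH (1 equiv), THF, 0 °C
Reagents that add atoms: none
Why: reductive removal of the auxiliary at the exocyclic carbonyl; no stereocentre is touched (the C2 descriptor changes only through CIP priorities).

**Step 14**
Reactants: 23 the primary alcohol
Product: 24 (2R,3R)-3-[3,4-bis(benzyloxy)phenyl]-2-[Chr]-3-(triethylsilyloxy)propanal
Conditions: Dess–Martin periodinane, NaHCO3, CH2Cl2, 0 °C; used at once
Reagents that add atoms: none
Why: Dess–Martin oxidation under buffered, cold conditions gives the α-aryl aldehyde without α-epimerisation.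

**Step 15**
Reactants: 25 5-bromoresorcinol
Product: 26 1,3-bis(benzyloxy)-5-bromobenzene
Conditions: BnBr, K2CO3, DMF, 50 °C
Reagents that add atoms: benzyl bromide, BrCc1ccccc1
Why: Williamson etherification of both phenols.

**Step 16**
Reactants: 26 1,3-bis(benzyloxy)-5-bromobenzene
Product: 27 1,5-bis(benzyloxy)-3-bromo-2-iodobenzene
Conditions: NIS, CF3CO2H (cat.), MeCN, 0 °C to rt
Reagents that add atoms: N-iodosuccinimide, O=C1CCC(=O)N1I
Why: electrophilic aromatic iodination at the carbon para to one benzyloxy group and ortho to the other, next to bromine, which is the most activated site.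

**Step 17**
Reactants: 24 the aldehyde; 27 1,5-bis(benzyloxy)-3-bromo-2-iodobenzene
Product: 29 1-[2,4-bis(benzyloxy)-6-bromophenyl]-3-[3,4-bis(benzyloxy)phenyl]-2-[Chr]-3-(triethylsilyloxy)propan-1-ol (C1 epimers), via arylmagnesium chloride 28 (not isolated)
Conditions: 27, i-PrMgCl·LiCl, THF, −40 °C; then 24, −40 to −10 °C; aq NH4Cl
Reagents that add atoms: none
Why: iodine–magnesium exchange is selective for C–I over C–Br and the Grignard reagent adds 1,2 to the aldehyde; the new carbinol centre is uncontrolled and is oxidised away in step 20.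

**Step 18**
Reactants: 29 the bromoaryl carbinol
Product: 30 1-[2,4-bis(benzyloxy)-6-bromophenyl]-3-[3,4-bis(benzyloxy)phenyl]-2-[Chr-OH]propane-1,3-diol (C1 epimers)
Conditions: TBAF (3 equiv), THF, 0 °C to rt
Reagents that add atoms: none
Why: fluoride cleaves both silyl ethers under non-acidic conditions that the ionisable benzylic alcohols tolerate.

**Step 19**
Reactants: 30 the bromo triol
Product: 31 (2R,3S,4RS)-5,7-bis(benzyloxy)-2-[3,4-bis(benzyloxy)phenyl]-3-[Chr-OH]chroman-4-ol (2,3-cis)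
Conditions: CuI (20 mol %), 3,4,7,8-tetramethyl-1,10-phenanthroline (40 mol %), Cs2CO3, toluene (0.02 M, degassed), 110 °C
Reagents that add atoms: none
Why: intramolecular Ullmann-type O-arylation; only the C3 hydroxyl can reach the C–Br carbon through a six-membered ring and its C–O bond is not broken, so the syn aldol array becomes the 2,3-cis chroman (3S here is the target's 3R, a CIP change only).

**Step 20**
Reactants: 31 the bis(chroman-4-ol)
Product: 32 (2R,3R)-5,7-bis(benzyloxy)-2-[3,4-bis(benzyloxy)phenyl]-3-{(2S)-5,7-bis(benzyloxy)-2-[4-(benzyloxy)phenyl]-4-oxochroman-8-yl}chroman-4-one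
Conditions: Dess–Martin periodinane (3 equiv), NaHCO3, CH2Cl2, 0 °C to rt; pH 7 work-up, neutral silica
Reagents that add atoms: none
Why: Dess–Martin oxidation converts both benzylic alcohols to the ketones without base, so the cis C3–H and both C2 centres are not equilibrated.

**Step 21**
Reactants: 32 the heptabenzyl diketone
Product: 33 (2R,3R)-2-(3,4-dihydroxyphenyl)-5,7-dihydroxy-3-[(2S)-5,7-dihydroxy-2-(4-hydroxyphenyl)-4-oxochroman-8-yl]chroman-4-one
Conditions: H2 (1 atm), 10% Pd/C, EtOAc/THF, rt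
Reagents that add atoms: none
Why: hydrogenolysis removes all seven benzyl ethers under neutral conditions that leave the ketones and the three stereocentres untouched.

**Compound list**
1 | 2',4',6'-trihydroxyacetophenone | CC(=O)c1c(O)cc(O)cc1O | starting material
2 | 1-[2,4-bis(benzyloxy)-6-hydroxyphenyl]ethanone | CC(=O)c1c(O)cc(OCc2ccccc2)cc1OCc1ccccc1 | intermediate
3 | allyl bromide | C=CCBr | starting material
4 | 1-[2-(allyloxy)-4,6-bis(benzyloxy)phenyl]ethanone | CC(=O)c1c(OCC=C)cc(OCc2ccccc2)cc1OCc1ccccc1 | intermediate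
5 | 6-acetyl-2-allyl-3,5-bis(benzyloxy)cyclohexa-3,5-dien-1-one (racemic) | CC(=O)C1=C(OCc2ccccc2)C=C(OCc2ccccc2)C(CC=C)C1=O | intermediate (not isolated)
6 | 1-[3-allyl-4,6-bis(benzyloxy)-2-hydroxyphenyl]ethanone | CC(=O)c1c(O)c(CC=C)c(OCc2ccccc2)cc1OCc1ccccc1 | intermediate
7 | N,N-dimethylformamide dimethyl acetal | COC(OC)N(C)C | starting material
8 | (E)-1-[3-allyl-4,6-bis(benzyloxy)-2-hydroxyphenyl]-3-(dimethylamino)prop-2-en-1-one | CN(C)/C=C/C(=O)c1c(O)c(CC=C)c(OCc2ccccc2)cc1OCc1ccccc1 | intermediate (not isolated)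
9 | 8-allyl-5,7-bis(benzyloxy)-4H-chromen-4-one | O=c1ccoc2c(CC=C)c(OCc3ccccc3)cc(OCc3ccccc3)c12 | intermediate
10 | 4-(benzyloxy)phenylboronic acid | OB(O)c1ccc(OCc2ccccc2)cc1 | starting material
11 | (2S)-8-allyl-5,7-bis(benzyloxy)-2-[4-(benzyloxy)phenyl]chroman-4-one | O=C1C[C@@H](c2ccc(OCc3ccccc3)cc2)Oc2c(CC=C)c(OCc3ccccc3)cc(OCc3ccccc3)c12 | intermediate
12 | (2S,4S)-8-allyl-5,7-bis(benzyloxy)-2-[4-(benzyloxy)phenyl]chroman-4-ol | O[C@H]1C[C@@H](c2ccc(OCc3ccccc3)cc2)Oc2c(CC=C)c(OCc3ccccc3)cc(OCc3ccccc3)c12 | intermediate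
13 | (2S,4S)-8-allyl-5,7-bis(benzyloxy)-2-[4-(benzyloxy)phenyl]-4-(tert-butyldimethylsilyloxy)chromane | CC(C)(C)[Si](C)(C)O[C@H]1C[C@@H](c2ccc(OCc3ccccc3)cc2)Oc2c(CC=C)c(OCc3ccccc3)cc(OCc3ccccc3)c12 | intermediate
14 | 2-[Chr]acetaldehyde | CC(C)(C)[Si](C)(C)O[C@H]1C[C@@H](c2ccc(OCc3ccccc3)cc2)Oc2c(CC=O)c(OCc3ccccc3)cc(OCc3ccccc3)c12 | intermediate
15 | 2-[Chr]acetic acid | CC(C)(C)[Si](C)(C)O[C@H]1C[C@@H](c2ccc(OCc3ccccc3)cc2)Oc2c(CC(=O)O)c(OCc3ccccc3)cc(OCc3ccccc3)c12 | intermediate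
16 | (R)-4-benzyloxazolidin-2-one | O=C1N[C@H](Cc2ccccc2)CO1 | starting material
17 | 2-[Chr]acetic pivalic anhydride | CC(C)(C)[Si](C)(C)O[C@H]1C[C@@H](c2ccc(OCc3ccccc3)cc2)Oc2c(CC(=O)OC(=O)C(C)(C)C)c(OCc3ccccc3)cc(OCc3ccccc3)c12 | intermediate (not isolated)
18 | (4R)-4-benzyl-3-{2-[Chr]acetyl}oxazolidin-2-one | CC(C)(C)[Si](C)(C)O[C@H]1C[C@@H](c2ccc(OCc3ccccc3)cc2)Oc2c(CC(=O)N3C(=O)OC[C@H]3Cc3ccccc3)c(OCc3ccccc3)cc(OCc3ccccc3)c12 | intermediate
19 | 3,4-bis(benzyloxy)benzaldehyde | O=Cc1ccc(OCc2ccccc2)c(OCc2ccccc2)c1 | starting material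
20 | Z-dibutylboron enolate of 18 | CCCCB(CCCC)O/C(=C\c1c(OCc2ccccc2)cc(OCc2ccccc2)c2c1O[C@H](c1ccc(OCc3ccccc3)cc1)C[C@@H]2O[Si](C)(C)C(C)(C)C)N1C(=O)OC[C@H]1Cc1ccccc1 | intermediate (not isolated)
21 | (4R)-4-benzyl-3-{(2R,3R)-3-[3,4-bis(benzyloxy)phenyl]-3-hydroxy-2-[Chr]propanoyl}oxazolidin-2-one | O=C(N1C(=O)OC[C@H]1Cc1ccccc1)[C@H](c1c(OCc2ccccc2)cc(OCc2ccccc2)c2c1O[C@H](c1ccc(OCc3ccccc3)cc1)C[C@@H]2O[Si](C)(C)C(C)(C)C)[C@@H](O)c1ccc(OCc2ccccc2)c(OCc2ccccc2)c1 | intermediate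
22 | (4R)-4-benzyl-3-{(2R,3R)-3-[3,4-bis(benzyloxy)phenyl]-2-[Chr]-3-(triethylsilyloxy)propanoyl}oxazolidin-2-one | O=C(N1C(=O)OC[C@H]1Cc1ccccc1)[C@H](c1c(OCc2ccccc2)cc(OCc2ccccc2)c2c1O[C@H](c1ccc(OCc3ccccc3)cc1)C[C@@H]2O[Si](C)(C)C(C)(C)C)[C@@H](O[Si](CC)(CC)CC)c1ccc(OCc2ccccc2)c(OCc2ccccc2)c1 | intermediate
23 | (2S,3R)-3-[3,4-bis(benzyloxy)phenyl]-2-[Chr]-3-(triethylsilyloxy)propan-1-ol | OC[C@H](c1c(OCc2ccccc2)cc(OCc2ccccc2)c2c1O[C@H](c1ccc(OCc3ccccc3)cc1)C[C@@H]2O[Si](C)(C)C(C)(C)C)[C@@H](O[Si](CC)(CC)CC)c1ccc(OCc2ccccc2)c(OCc2ccccc2)c1 | intermediate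
24 | (2R,3R)-3-[3,4-bis(benzyloxy)phenyl]-2-[Chr]-3-(triethylsilyloxy)propanal | O=C[C@H](c1c(OCc2ccccc2)cc(OCc2ccccc2)c2c1O[C@H](c1ccc(OCc3ccccc3)cc1)C[C@@H]2O[Si](C)(C)C(C)(C)C)[C@@H](O[Si](CC)(CC)CC)c1ccc(OCc2ccccc2)c(OCc2ccccc2)c1 | intermediate
25 | 5-bromoresorcinol | Oc1cc(O)cc(Br)c1 | starting material
26 | 1,3-bis(benzyloxy)-5-bromobenzene | Brc1cc(OCc2ccccc2)cc(OCc2ccccc2)c1 | intermediate
27 | 1,5-bis(benzyloxy)-3-bromo-2-iodobenzene | Brc1cc(OCc2ccccc2)cc(OCc2ccccc2)c1I | intermediate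
28 | [2,4-bis(benzyloxy)-6-bromophenyl]magnesium chloride (LiCl complex) | Cl[Mg]c1c(Br)cc(OCc2ccccc2)cc1OCc1ccccc1 | intermediate (not isolated)
29 | 1-[2,4-bis(benzyloxy)-6-bromophenyl]-3-[3,4-bis(benzyloxy)phenyl]-2-[Chr]-3-(triethylsilyloxy)propan-1-ol, C2 and C3 as in 24, C1 epimers | OC(c1c(Br)cc(OCc2ccccc2)cc1OCc1ccccc1)[C@H](c1c(OCc2ccccc2)cc(OCc2ccccc2)c2c1O[C@H](c1ccc(OCc3ccccc3)cc1)C[C@@H]2O[Si](C)(C)C(C)(C)C)[C@@H](O[Si](CC)(CC)CC)c1ccc(OCc2ccccc2)c(OCc2ccccc2)c1 | intermediate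
30 | 1-[2,4-bis(benzyloxy)-6-bromophenyl]-3-[3,4-bis(benzyloxy)phenyl]-2-[Chr-OH]propane-1,3-diol, C2 and C3 as in 24, C1 epimers | OC(c1c(Br)cc(OCc2ccccc2)cc1OCc1ccccc1)[C@H](c1c(OCc2ccccc2)cc(OCc2ccccc2)c2c1O[C@H](c1ccc(OCc3ccccc3)cc1)C[C@@H]2O)[C@@H](O)c1ccc(OCc2ccccc2)c(OCc2ccccc2)c1 | intermediate
31 | (2R,3S,4RS)-5,7-bis(benzyloxy)-2-[3,4-bis(benzyloxy)phenyl]-3-[Chr-OH]chroman-4-ol (2,3-cis) | OC1c2c(OCc3ccccc3)cc(OCc3ccccc3)cc2O[C@@H](c2ccc(OCc3ccccc3)c(OCc3ccccc3)c2)[C@H]1c1c(OCc2ccccc2)cc(OCc2ccccc2)c2c1O[C@H](c1ccc(OCc3ccccc3)cc1)C[C@@H]2O | intermediate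
32 | (2R,3R)-5,7-bis(benzyloxy)-2-[3,4-bis(benzyloxy)phenyl]-3-{(2S)-5,7-bis(benzyloxy)-2-[4-(benzyloxy)phenyl]-4-oxochroman-8-yl}chroman-4-one | O=C1c2c(OCc3ccccc3)cc(OCc3ccccc3)cc2O[C@@H](c2ccc(OCc3ccccc3)c(OCc3ccccc3)c2)[C@H]1c1c(OCc2ccccc2)cc(OCc2ccccc2)c2c1O[C@H](c1ccc(OCc3ccccc3)cc1)CC2=O | intermediate
33 | (2R,3R)-2-(3,4-dihydroxyphenyl)-5,7-dihydroxy-3-[(2S)-5,7-dihydroxy-2-(4-hydroxyphenyl)-4-oxochroman-8-yl]chroman-4-one | O=C1c2c(O)cc(O)cc2O[C@@H](c2ccc(O)c(O)c2)[C@H]1c1c(O)cc(O)c2c1O[C@H](c1ccc(O)cc1)CC2=O | target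

**Totals**
Total step count: 21. Longest linear sequence: 19 steps (steps 1–14 and 17–21); steps 15–16 make the ring-A iodide 27.

**Three steps most likely to fail**

Step 11 (boron aldol). The crowded 2,6-dioxygenated arylacetyl enolate may react sluggishly, and Bu2BOTf may ionise the very electron-rich benzylic silyl ether. The fallback makes the same C2–C3 bond by a crossed Claisen-type acylation followed by a chelation-controlled reduction. It sets out from acid 15 and comes back at alcohol 23. Acid 15, through anhydride 17, is joined to (S)-4-benzyloxazolidin-2-one to give (4S)-4-benzyl-3-{2-[Chr]acetyl}oxazolidin-2-one F1. Its sodium enolate (NaN(SiMe3)2, THF, −78 °C) is C-acylated anti to the benzyl group by 3,4-bis(benzyloxy)benzoyl chloride F2 (from the commercial acid and oxalyl chloride). This gives (4S)-4-benzyl-3-{(2R)-3-[3,4-bis(benzyloxy)phenyl]-3-oxo-2-[Chr]propanoyl}oxazolidin-2-one F3, which must be kept cold and base-free because its α-aryl centre is labile. Zn(BH4)2 (CH2Cl2/Et2O, −20 °C) reduces the chelated keto imide to the syn alcohol (4S)-4-benzyl-3-{(2R,3R)-3-[3,4-bis(benzyloxy)phenyl]-3-hydroxy-2-[Chr]propanoyl}oxazolidin-2-one F4. TESCl/imidazole gives (4S)-4-benzyl-3-{(2R,3R)-3-[3,4-bis(benzyloxy)phenyl]-2-[Chr]-3-(triethylsilyloxy)propanoyl}oxazolidin-2-one F5, and LiBH4 removes the auxiliary to give 23.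

Step 17 (aryl Grignard addition). The 2,6-disubstituted, basic Grignard reagent may enolise the α-aryl aldehyde or decompose through the aryne. The fallback drops the preformed organometallic and couples iodide 27 with aldehyde 24 under Barbier-type Nozaki–Hiyama–Kishi conditions (CrCl2 4 equiv, NiCl2 2 mol %, DMF, rt). Nickel inserts into C–I only, and the non-basic arylchromium species adds to the aldehyde. It sets out from 24 and 27 and comes back at 29, with no new compound, F0.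

Step 19 (copper-catalysed ring closure). The hindered secondary benzylic alkoxide may couple slowly, or the bromide may be reduced. The fallback closes ring C by a base-mediated intramolecular SNAr on a fluoroarene instead, again with retention at the carbinol carbon. It sets out from aldehyde 24 and comes back at 31. Commercial 5-fluororesorcinol is benzylated (BnBr, K2CO3) to 1,3-bis(benzyloxy)-5-fluorobenzene F6 and iodinated (NIS) to 1,5-bis(benzyloxy)-3-fluoro-2-iodobenzene F7. Exchange with i-PrMgCl·LiCl at −40 °C gives [2,4-bis(benzyloxy)-6-fluorophenyl]magnesium chloride F8, which adds to 24 to give 1-[2,4-bis(benzyloxy)-6-fluorophenyl]-3-[3,4-bis(benzyloxy)phenyl]-2-[Chr]-3-(triethylsilyloxy)propan-1-ol F9. TBAF gives 1-[2,4-bis(benzyloxy)-6-fluorophenyl]-3-[3,4-bis(benzyloxy)phenyl]-2-[Chr-OH]propane-1,3-diol F10. KOt-Bu (THF/DMF, 60–80 °C) then displaces fluoride through the six-membered transition state to give 31.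

**Further compounds**
F1 | step 11 | (4S)-4-benzyl-3-{2-[Chr]acetyl}oxazolidin-2-one | CC(C)(C)[Si](C)(C)O[C@H]1C[C@@H](c2ccc(OCc3ccccc3)cc2)Oc2c(CC(=O)N3C(=O)OC[C@@H]3Cc3ccccc3)c(OCc3ccccc3)cc(OCc3ccccc3)c12
F2 | step 11 | 3,4-bis(benzyloxy)benzoyl chloride | O=C(Cl)c1ccc(OCc2ccccc2)c(OCc2ccccc2)c1
F3 | step 11 | (4S)-4-benzyl-3-{(2R)-3-[3,4-bis(benzyloxy)phenyl]-3-oxo-2-[Chr]propanoyl}oxazolidin-2-one | O=C(N1C(=O)OC[C@@H]1Cc1ccccc1)[C@H](c1c(OCc2ccccc2)cc(OCc2ccccc2)c2c1O[C@H](c1ccc(OCc3ccccc3)cc1)C[C@@H]2O[Si](C)(C)C(C)(C)C)C(=O)c1ccc(OCc2ccccc2)c(OCc2ccccc2)c1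
F4 | step 11 | (4S)-4-benzyl-3-{(2R,3R)-3-[3,4-bis(benzyloxy)phenyl]-3-hydroxy-2-[Chr]propanoyl}oxazolidin-2-one | O=C(N1C(=O)OC[C@@H]1Cc1ccccc1)[C@H](c1c(OCc2ccccc2)cc(OCc2ccccc2)c2c1O[C@H](c1ccc(OCc3ccccc3)cc1)C[C@@H]2O[Si](C)(C)C(C)(C)C)[C@@H](O)c1ccc(OCc2ccccc2)c(OCc2ccccc2)c1
F5 | step 11 | (4S)-4-benzyl-3-{(2R,3R)-3-[3,4-bis(benzyloxy)phenyl]-2-[Chr]-3-(triethylsilyloxy)propanoyl}oxazolidin-2-one | O=C(N1C(=O)OC[C@@H]1Cc1ccccc1)[C@H](c1c(OCc2ccccc2)cc(OCc2ccccc2)c2c1O[C@H](c1ccc(OCc3ccccc3)cc1)C[C@@H]2O[Si](C)(C)C(C)(C)C)[C@@H](O[Si](CC)(CC)CC)c1ccc(OCc2ccccc2)c(OCc2ccccc2)c1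
F0 | step 17 | none | none
F6 | step 19 | 1,3-bis(benzyloxy)-5-fluorobenzene | Fc1cc(OCc2ccccc2)cc(OCc2ccccc2)c1
F7 | step 19 | 1,5-bis(benzyloxy)-3-fluoro-2-iodobenzene | Fc1cc(OCc2ccccc2)cc(OCc2ccccc2)c1I
F8 | step 19 | [2,4-bis(benzyloxy)-6-fluorophenyl]magnesium chloride | Cl[Mg]c1c(F)cc(OCc2ccccc2)cc1OCc1ccccc1
F9 | step 19 | 1-[2,4-bis(benzyloxy)-6-fluorophenyl]-3-[3,4-bis(benzyloxy)phenyl]-2-[Chr]-3-(triethylsilyloxy)propan-1-ol | OC(c1c(F)cc(OCc2ccccc2)cc1OCc1ccccc1)[C@H](c1c(OCc2ccccc2)cc(OCc2ccccc2)c2c1O[C@H](c1ccc(OCc3ccccc3)cc1)C[C@@H]2O[Si](C)(C)C(C)(C)C)[C@@H](O[Si](CC)(CC)CC)c1ccc(OCc2ccccc2)c(OCc2ccccc2)c1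
F10 | step 19 | 1-[2,4-bis(benzyloxy)-6-fluorophenyl]-3-[3,4-bis(benzyloxy)phenyl]-2-[Chr-OH]propane-1,3-diol | OC(c1c(F)cc(OCc2ccccc2)cc1OCc1ccccc1)[C@H](c1c(OCc2ccccc2)cc(OCc2ccccc2)c2c1O[C@H](c1ccc(OCc3ccccc3)cc1)C[C@@H]2O)[C@@H](O)c1ccc(OCc2ccccc2)c(OCc2ccccc2)c1
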